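Assumption: the target is treated as the open keto acid as drawn (its lactol ring–chain tautomer is the same substance). It has no stereocenter; the single carbon stereocenter carried by compounds 8 to 12 is racemic and is destroyed in step 7.

Atom labels used below: ring C1 (CO2H), C2 (OH), C3, C4 (OMe), C5, C6 (chain); chain C1' (ArCH2), C2' (C=O), C3' to C13' (C13' bears the OH).

## Analysis of the target

Target 14 is a benzoic acid with four ring substituents: CO2H at C1, OH at C2, OMe at C4 and a 13-hydroxy-2-oxotridecyl chain at C6. The carboxyl group therefore sits at the most crowded ring position, between the phenol and the chain. The chain is unbranched: a benzylic methylene C1', a ketone C2' and eleven further methylenes ending in a primary alcohol. There is no stereocenter, so the task is regiochemistry and functional-group differentiation, not configuration. Several groups are sensitive: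
- the keto acid can close to a lactol and dehydrate to a 3-alkylisocoumarin in acid;
- the C1' methylene between arene and ketone is acidic and easily oxidised;
- the electron-rich salicylic acid can decarboxylate when heated in acid;
- the two ring oxygens differ only by one methyl group and must be told apart.

The hard part is to put a carboxyl carbon between two ortho substituents of an electron-rich ring with a single regiochemistry, next to a chain whose ketone is one carbon away from the ring. The strategy rests on the five-atom path C(carboxyl)–C1–C6–C1'–C2'. A bond between its two ends gives a 2-alkylindan-1-one, with the carboxyl carbon as the ring ketone and C2' as its α-carbon. Without the carboxyl carbon the arene is a 3,5-dioxygenated benzyl unit, and with two methoxy groups its two positions ortho to the chain are equivalent.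

## Retrosynthetic reasoning

Target 14 is first traced to its acetate 13, since the primary alcohol must be masked through the Lewis-acid steps and an acetate falls off in the basic medium of the last step. The acid carbon and the C2' ketone of 13 are then reconnected into one C–C bond, through hydroperoxide 12, to give the 7-hydroxyindanone 11. This cut is chosen because C2 of the indanone is the only enolisable position of 11, so enolate oxygenation can only occur at the carbon that must become C2'. Forward, the reaction has to oxygenate that carbon and fragment the ring between it and the ketone carbon, leaving the keto acid open.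

Indanone 11 is traced to the dimethyl ether 10 by re-methylating the C7 oxygen. Differentiation of the two oxygens is placed here, and not before ring formation, because only the ring ketone lies peri to one methoxy group and can hold a Lewis acid against it. Working forward from a symmetrical ring, nothing has to be differentiated until the ketone exists.

The key disconnection cuts the bond between the ring ketone carbon and the arene carbon C7a of 10. This leads through acid chloride 9 to the 2-benzylalkanoic acid 8. The bond is cut here because it is the only ring bond whose formation is an electrophilic substitution on a doubly activated carbon. The 3,5-dimethoxyphenyl ring of 8 also offers only one kind of position to a five-membered closure. Forward, one C–C bond and one ring are made, and the full carbon skeleton of 14 is already present in 8.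

Acid 8 is traced to the disubstituted malonic acid 7 by adding a carboxyl group, and 7 to its dibenzyl ester 6. Benzyl esters are chosen over simple alkyl esters because they are removed by hydrogenolysis, which leaves the acetate in place. An alkaline hydrolysis would strip the acetate and require re-protection, and heating the resulting ω-hydroxy acid for decarboxylation would invite oligoester formation.

Malonate 6 is cut at its two C–C bonds to the quaternary carbon: first to the monoalkyl malonate 4 and benzylic bromide 5, then to dibenzyl malonate 3 and bromo acetate 2, which comes from bromo alcohol 1. The unreactive alkyl bromide is introduced first, with 3 in excess. The reactive benzylic bromide is kept for the second, more hindered alkylation, where over-alkylation is impossible.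

## Alternatives that were turned down

Alternative 1: The isocoumarin A1 would be cut at the C6–C1' bond and the lactone C–O bond into 2-(benzyloxy)-4-methoxybenzoic acid A2 and the acyl sulfoxonium ylide A3.
- Forward key step: a cationic pentamethylcyclopentadienyl rhodium catalyst in its trivalent state, with a silver activator and an acetate base, metalates the only free C–H bond ortho to the carboxylate of A2. It takes up A3 as a carbene with loss of the sulfoxide and delivers the acylmethyl group to C6; the keto acid then closes to A1.
- For: it is convergent, it assembles the whole skeleton in one step, and the site is unambiguous because the other ortho position is blocked.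
- Against: three operations follow the key step. The benzyl ether must be removed without hydrogenating the C3–C4 enol lactone double bond, the silyl ether removed, and the lactone opened. A3 must be prepared, the catalyst is costly, and an electron-rich benzoic acid with an ortho alkoxy group may metalate slowly or protodecarboxylate.
- Comparison: this route is stronger on convergence and about level on step count. The chosen route offers instead commodity reagents only, no directing-group catalysis, ring oxygens that start identical and are separated by chelation, and a last step that gives the open keto acid directly and not a lactone that tends to re-close.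

Alternative 2: Dimethyl 3,5-dimethoxyhomophthalate A4 would be cut at both the C6–C1' and the C1–carboxyl bonds into the silyl aryl triflate A5 and dimethyl malonate A6.
- Forward key step: fluoride releases the aryne from A5. The malonate carbanion adds to the aryne carbon remote from the flanking methoxy group, the aryl anion closes onto an ester carbonyl, and the four-membered ring opens, a net insertion into a C–CO2Me bond.
- For: both adjacent carbon substituents are set in one mild step, the methoxy group fixes the regiochemistry inductively, and no ring has to be cleaved afterwards.
- Against: A4 carries only C1' and an ester where C2' should be. The ketone and its eleven-carbon chain must still be built from the aliphatic ester beside the aromatic one, which needs selective hydrolysis, activation and acylation of a carbon nucleophile. A5 is not a shelf compound and costs several steps, and the peri demethylation is still required.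
- Comparison: it equals the chosen route in regiochemical certainty and is better in that nothing is cleaved, but it is clearly longer. The chosen route attaches the whole chain by simple alkylation before the ring bond is formed.

Alternative 3: The dihydroresorcylate A7 would be cut at the C1–C6 and C3–C4 bonds into the enoate A8 and methyl acetoacetate A9.
- Forward key step: under alkoxide base the methylene of A9 adds to the β-carbon of A8 (Michael addition). The methyl carbon of A9 is then acylated by the enoate ester (Claisen condensation), closing the six-membered ring of A7. Its two trans centres vanish on aromatisation.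
- For: the ring is built from cheap acyclic pieces with every substituent placed by construction, and no aromatic substitution is needed. It is the only one of the four routes that could be adapted freely to other ring patterns.
- Against: A8 takes several steps, and its γ-protons invite base-induced deconjugation. After the annulation the cyclic 1,3-dione must be O-methylated at only one of its two enol oxygens and then dehydrogenated. A ketal, a benzyl ether and a hindered salicylate ester remain to be removed.
- Comparison: it is the longest of the four and passes the OH/OMe distinction to a less reliable step. The chosen route is shorter and settles that distinction by chelation.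

Key step: step 5

## Route

Step 1
Reactants: 1 11-bromoundecan-1-ol
Product: 2 11-bromoundecyl acetate
Conditions: Ac2O, Et3N, DMAP (cat.), CH2Cl2, 0 °C → rt
Reagents that add atoms: acetic anhydride, CC(=O)OC(C)=O
Why: Acetylation of a primary alcohol by nucleophilic acyl substitution with DMAP catalysis; unlike a silyl or benzyl ether, the acetate survives oxalyl chloride, SnCl4 and BCl3 later and leaves in the basic last step.

Step 2
Reactants: 3 dibenzyl malonate (1.5–2 equiv); 2 11-bromoundecyl acetate
Product: 4 dibenzyl 2-(11-acetoxyundecyl)malonate
Conditions: NaH, THF/DMF, 0 °C; then 2, NaI (cat.), 60 °C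
Reagents that add atoms: none
Why: Malonic ester alkylation (SN2) of the sodium enolate of 3 with a primary bromide under iodide catalysis; the less reactive electrophile goes in first and 3 is in excess so that a second alkylation is suppressed, and NaH in an aprotic medium avoids the transesterification of acetate and benzyl esters that an alkoxide in alcohol would cause.

Step 3
Reactants: 4 dibenzyl 2-(11-acetoxyundecyl)malonate; 5 3,5-dimethoxybenzyl bromide
Product: 6 dibenzyl 2-(11-acetoxyundecyl)-2-(3,5-dimethoxybenzyl)malonate
Conditions: NaH, THF/DMF, 0 °C; then 5, 0 °C → rt
Reagents that add atoms: none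
Why: Second malonate alkylation; the hindered enolate of 4 is matched with the reactive benzylic bromide, and the quaternary product cannot be alkylated further.

Step 4
Reactants: 6 dibenzyl 2-(11-acetoxyundecyl)-2-(3,5-dimethoxybenzyl)malonate
Product: 8 racemic 13-acetoxy-2-(3,5-dimethoxybenzyl)tridecanoic acid, via malonic acid 7 (not isolated)
Conditions: H2 (1 atm), 10% Pd/C, EtOAc, rt; filter; then xylenes, 140 °C
Reagents that add atoms: none
Why: Hydrogenolysis of the two benzyl esters leaves the acetate, the aryl methyl ethers and the C-benzyl bond untouched, and the disubstituted malonic acid 7 then decarboxylates thermally through the usual six-membered transition state; the new C2 stereocenter arises by unselective protonation of the enol and is racemic, which is harmless because step 7 destroys it.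

Step 5
Reactants: 8 racemic 13-acetoxy-2-(3,5-dimethoxybenzyl)tridecanoic acid
Product: 10 racemic 11-(5,7-dimethoxy-1-oxoindan-2-yl)undecyl acetate, via acid chloride 9 (not isolated)
Conditions: (COCl)2 (1.5 equiv), DMF (cat.), CH2Cl2, 0 °C → rt; concentrate; then SnCl4 (2.5 equiv), CH2Cl2 (dilute), −78 → 0 °C
Reagents that add atoms: oxalyl chloride, O=C(Cl)C(Cl)=O (supplies only the chlorine of 9; no reagent atom remains in 10)
Why: Intramolecular Friedel–Crafts acylation of a 3-arylpropanoyl chloride to an indan-1-one, a well-established reaction type. Oxalyl chloride with catalytic DMF turns acid 8 into acid chloride 9 without touching the acetate or the aryl ethers; SnCl4 then ionises or strongly polarises the C–Cl bond, and the acyl carbon is attacked by the ring carbon ortho to the tether, which is ortho to one methoxy group and para to the other, giving a Wheland intermediate that loses a proton. The five-membered ring closes 5-exo at the acyl carbon (its C–O π bond stays outside the ring) with the attacked arene bond inside the new ring, a strained geometry that the doubly activated ring carbon makes accessible. No stereocenter is made: the α-carbon of 8 is already racemic, is not touched, and disappears in step 7. The only selectivity needed is the site of acylation, and the substrate secures it, because the two carbons ortho to the tether are equivalent by symmetry and the carbon between the methoxy groups is para to the tether and out of reach, so only 10 can form. Intermolecular acylation is held back by dilution, and more than two equivalents of SnCl4 are used because the acetate carbonyl binds one. If the chelated Lewis acid removes some of the peri methyl group, that material is the product of step 6 and is carried forward.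

Step 6
Reactants: 10 racemic 11-(5,7-dimethoxy-1-oxoindan-2-yl)undecyl acetate
Product: 11 racemic 11-(7-hydroxy-5-methoxy-1-oxoindan-2-yl)undecyl acetate
Conditions: BCl3 (1 M in CH2Cl2, 2.5 equiv), CH2Cl2, −78 → 0 °C; then H2O/NaHCO3
Reagents that add atoms: none
Why: Chelation-controlled aryl methyl ether cleavage: BCl3 bridges the ketone oxygen and the peri 7-methoxy oxygen in a six-membered chelate and chloride removes that methyl group by SN2, while the 5-methoxy group para to the carbonyl has no such activation; the primary acetate tolerates BCl3 at or below 0 °C, and any that is lost only uncovers early the alcohol that step 7 frees anyway.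

Step 7
Reactants: 11 racemic 11-(7-hydroxy-5-methoxy-1-oxoindan-2-yl)undecyl acetate
Product: 14 2-hydroxy-6-(13-hydroxy-2-oxotridecyl)-4-methoxybenzoic acid (target), via α-hydroperoxide 12 (not isolated), via acetoxy keto acid 13 (not isolated)
Conditions: KOt-Bu (5 equiv), O2 (1 atm), t-BuOH/THF, 0 °C → rt; then 2 M aq. KOH, rt; then 1 M HCl, 0 °C, to pH 3
Reagents that add atoms: dioxygen, O=O
Why: Base-mediated autoxidative cleavage of an α-alkyl cyclic aryl ketone: the potassium enolate at C2, the only enolisable position, traps O2 to give hydroperoxide 12, whose peroxide oxygen adds to the ring carbonyl and fragments so that the carbonyl carbon becomes the C1 carboxylate and C2 becomes the C2' ketone of 13; aqueous KOH then saponifies the acetate. The racemic stereocenter is erased here, and cold, mild acidification keeps the keto acid from dehydrating to the isocoumarin.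

## Compound list

1 | 11-bromoundecan-1-ol | OCCCCCCCCCCCBr | starting material
2 | 11-bromoundecyl acetate | CC(=O)OCCCCCCCCCCCBr | intermediate
3 | dibenzyl malonate | O=C(CC(=O)OCc1ccccc1)OCc1ccccc1 | starting material
4 | dibenzyl 2-(11-acetoxyundecyl)malonate | CC(=O)OCCCCCCCCCCCC(C(=O)OCc1ccccc1)C(=O)OCc1ccccc1 | intermediate
5 | 3,5-dimethoxybenzyl bromide | COc1cc(CBr)cc(OC)c1 | starting material
6 | dibenzyl 2-(11-acetoxyundecyl)-2-(3,5-dimethoxybenzyl)malonate | COc1cc(CC(CCCCCCCCCCCOC(C)=O)(C(=O)OCc2ccccc2)C(=O)OCc2ccccc2)cc(OC)c1 | intermediate
7 | 2-(11-acetoxyundecyl)-2-(3,5-dimethoxybenzyl)malonic acid | COc1cc(CC(CCCCCCCCCCCOC(C)=O)(C(=O)O)C(=O)O)cc(OC)c1 | intermediate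
8 | racemic 13-acetoxy-2-(3,5-dimethoxybenzyl)tridecanoic acid | COc1cc(CC(CCCCCCCCCCCOC(C)=O)C(=O)O)cc(OC)c1 | intermediate
9 | racemic 13-chloro-12-(3,5-dimethoxybenzyl)-13-oxotridecyl acetate (acid chloride of 8) | COc1cc(CC(CCCCCCCCCCCOC(C)=O)C(=O)Cl)cc(OC)c1 | intermediate
10 | racemic 11-(5,7-dimethoxy-1-oxoindan-2-yl)undecyl acetate | COc1cc2c(c(OC)c1)C(=O)C(CCCCCCCCCCCOC(C)=O)C2 | intermediate
11 | racemic 11-(7-hydroxy-5-methoxy-1-oxoindan-2-yl)undecyl acetate | COc1cc(O)c2c(c1)CC(CCCCCCCCCCCOC(C)=O)C2=O | intermediate
12 | racemic 11-(2-hydroperoxy-7-hydroxy-5-methoxy-1-oxoindan-2-yl)undecyl acetate | COc1cc(O)c2c(c1)CC(CCCCCCCCCCCOC(C)=O)(OO)C2=O | intermediate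
13 | 2-(13-acetoxy-2-oxotridecyl)-6-hydroxy-4-methoxybenzoic acid | COc1cc(O)c(C(=O)O)c(CC(=O)CCCCCCCCCCCOC(C)=O)c1 | intermediate
14 | 2-hydroxy-6-(13-hydroxy-2-oxotridecyl)-4-methoxybenzoic acid | COc1cc(O)c(C(=O)O)c(CC(=O)CCCCCCCCCCCO)c1 | target

Total step count: 7. Longest linear sequence: 7 steps (1 → 14); compounds 3 and 5 are bought and enter in steps 2 and 3.

## Steps least certain to work

Step 5 (key step). The five-membered closure is strained, so intermolecular acylation may compete and give oligomers. The strong Lewis acid may also attack the acetate or the methyl ethers in an uncontrolled way. The fallback changes the acyl donor and sets out from malonic acid 7, taken from step 4 after the hydrogenolysis and before heating. Condensation with isopropenyl acetate and catalytic H2SO4 should give the Meldrum's acid derivative 11-[5-(3,5-dimethoxybenzyl)-2,2-dimethyl-4,6-dioxo-1,3-dioxan-5-yl]undecyl acetate F1. Heating F1 with catalytic Sc(OTf)3 in nitromethane lets the dioxanedione acylate the same ring carbon. The ring-opened β-keto acid then loses acetone and CO2, and the route is rejoined at 10 without an acid chloride or a stoichiometric strong Lewis acid.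

Step 7. Three processes threaten this step:
- Under base and O2 the product can be oxygenated a second time at its acidic C1' methylene, which would shorten the chain.
- The phenoxide of 11 donates into the ring carbonyl, so the hydroperoxide may fail to fragment and stall at the α-oxygenated ketone.
- The phenoxide itself may be oxidised.

The fallback cleaves the same bond without a basic oxygen atmosphere and sets out from 11. Silylation with TBSOTf and Et3N at both the phenol and the enol oxygen should give 11-[3,4-bis(tert-butyldimethylsilyloxy)-6-methoxy-1H-inden-2-yl]undecyl acetate F2. Ozonolysis of its enol ether double bond (O3, CH2Cl2, −78 °C, then Me2S) should give tert-butyldimethylsilyl 2-(13-acetoxy-2-oxotridecyl)-6-(tert-butyldimethylsilyloxy)-4-methoxybenzoate F3. K2CO3 in aqueous methanol then removes the silyl ester, the aryl silyl ether and the acetate, and the route is rejoined at 14.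

Step 6. Excess BCl3 or warming may erode the selectivity between the two methyl ethers or cleave the acetate, and the boron chelate may enolise the ketone and cause condensation. The fallback moves the demethylation behind the ring cleavage and sets out from 10:
- Cleavage of 10 under the conditions of step 7 (KOt-Bu, O2, then aqueous KOH and acid), here without a phenoxide present, should give 2-(13-hydroxy-2-oxotridecyl)-4,6-dimethoxybenzoic acid F4.
- Warm Ac2O and pyridine acetylate the alcohol and close the enol lactone to 11-(6,8-dimethoxy-1-oxo-1H-isochromen-3-yl)undecyl acetate F5.
- BCl3 at −78 °C removes the methyl group peri to the lactone carbonyl of this non-enolisable substrate, giving 11-(8-hydroxy-6-methoxy-1-oxo-1H-isochromen-3-yl)undecyl acetate F6.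
- KOH in aqueous ethanol opens the lactone and removes the acetate, and cold acidification rejoins the route at 14.

Step 2. The monoalkylated malonate is itself acidic, so a second alkylation may compete and complicate the separation from excess 3. The fallback makes the first C–C bond by condensation and sets out from 5 and 3. 3,5-Dimethoxybenzaldehyde F7 can be bought or made from 5 by Kornblum oxidation (DMSO, NaHCO3, heat). Knoevenagel condensation of F7 with 3 (piperidinium acetate, toluene, water removal) should give dibenzyl 2-(3,5-dimethoxybenzylidene)malonate F8. Conjugate reduction with NaBH4 in THF/i-PrOH at 0 °C should give dibenzyl 2-(3,5-dimethoxybenzyl)malonate F9, which cannot be over-substituted. Alkylation of F9 with 2 (NaH, DMF, NaI, 60 °C) rejoins the route at 6.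

## Further compounds

F1 | step 5 | 11-[5-(3,5-dimethoxybenzyl)-2,2-dimethyl-4,6-dioxo-1,3-dioxan-5-yl]undecyl acetate | COc1cc(CC2(CCCCCCCCCCCOC(C)=O)C(=O)OC(C)(C)OC2=O)cc(OC)c1
F2 | step 7 | 11-[3,4-bis(tert-butyldimethylsilyloxy)-6-methoxy-1H-inden-2-yl]undecyl acetate | COc1cc2c(c(O[Si](C)(C)C(C)(C)C)c1)C(O[Si](C)(C)C(C)(C)C)=C(CCCCCCCCCCCOC(C)=O)C2
F3 | step 7 | tert-butyldimethylsilyl 2-(13-acetoxy-2-oxotridecyl)-6-(tert-butyldimethylsilyloxy)-4-methoxybenzoate | COc1cc(O[Si](C)(C)C(C)(C)C)c(C(=O)O[Si](C)(C)C(C)(C)C)c(CC(=O)CCCCCCCCCCCOC(C)=O)c1
F4 | step 6 | 2-(13-hydroxy-2-oxotridecyl)-4,6-dimethoxybenzoic acid | COc1cc(OC)c(C(=O)O)c(CC(=O)CCCCCCCCCCCO)c1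
F5 | step 6 | 11-(6,8-dimethoxy-1-oxo-1H-isochromen-3-yl)undecyl acetate | COc1cc(OC)c2c(c1)C=C(CCCCCCCCCCCOC(C)=O)OC2=O
F6 | step 6 | 11-(8-hydroxy-6-methoxy-1-oxo-1H-isochromen-3-yl)undecyl acetate | COc1cc(O)c2c(c1)C=C(CCCCCCCCCCCOC(C)=O)OC2=O
F7 | step 2 | 3,5-dimethoxybenzaldehyde (bought, or made from 5) | COc1cc(C=O)cc(OC)c1
F8 | step 2 | dibenzyl 2-(3,5-dimethoxybenzylidene)malonate | COc1cc(C=C(C(=O)OCc2ccccc2)C(=O)OCc2ccccc2)cc(OC)c1
F9 | step 2 | dibenzyl 2-(3,5-dimethoxybenzyl)malonate | COc1cc(CC(C(=O)OCc2ccccc2)C(=O)OCc2ccccc2)cc(OC)c1
A1 | alternative 1 | 8-(benzyloxy)-3-[11-(tert-butyldimethylsilyloxy)undecyl]-6-methoxyisochromen-1-one | COc1cc2C=C(CCCCCCCCCCCO[Si](C)(C)C(C)(C)C)OC(=O)c2c(OCc3ccccc3)c1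
A2 | alternative 1 | 2-(benzyloxy)-4-methoxybenzoic acid | COc1ccc(C(=O)O)c(OCc2ccccc2)c1
A3 | alternative 1 | 13-(tert-butyldimethylsilyloxy)-1-[dimethyl(oxo)-λ6-sulfanylidene]tridecan-2-one | CS(C)(=O)=CC(=O)CCCCCCCCCCCO[Si](C)(C)C(C)(C)C
A4 | alternative 2 | dimethyl 3,5-dimethoxyhomophthalate | COC(=O)Cc1cc(OC)cc(OC)c1C(=O)OC
A5 | alternative 2 | 3,5-dimethoxy-2-(trimethylsilyl)phenyl trifluoromethanesulfonate | COc1cc(OC)c([Si](C)(C)C)c(OS(=O)(=O)C(F)(F)F)c1
A6 | alternative 2 | dimethyl malonate | COC(=O)CC(=O)OC
A7 | alternative 3 | racemic methyl trans-2-{[2-(11-(benzyloxy)undecyl)-1,3-dioxolan-2-yl]methyl}-4,6-dioxocyclohexane-1-carboxylate (relative configuration drawn) | COC(=O)[C@@H]1C(=O)CC(=O)C[C@H]1CC1(CCCCCCCCCCCOCc2ccccc2)OCCO1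
A8 | alternative 3 | methyl (E)-4-[2-(11-(benzyloxy)undecyl)-1,3-dioxolan-2-yl]but-2-enoate | COC(=O)/C=C/CC1(CCCCCCCCCCCOCc2ccccc2)OCCO1
A9 | alternative 3 | methyl acetoacetate | COC(=O)CC(C)=O
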